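**Retrosynthetic overview**
- The target comes from its 4′-O-TIPS ether by desilylation.
- The pyran ring (O1–C2 bond) and the C3 stereocentre are made together by an enantioselective anti-Markovnikov 6-endo hydroetherification of a 2-(2-arylallyl)phenol. This is the key C–O step and the proposed new method.
- That phenol comes from one thermal operation on a bis-ether: a propargyl Claisen/oxa-6π sequence closes the B-ring chromene, and an aromatic Claisen forms C4–C4a.
- The bis-ether comes from a Mitsunobu coupling of C2v-symmetric 2,6-dihydroxy-4-methoxybenzaldehyde with a 2-arylallyl alcohol built from 2,4-dihydroxyacetophenone.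
- Ring order: both benzene rings are bought, the chromene ring is formed in step 7, and the pyran ring in step 8.

Assumption: the descriptor in the given SMILES corresponds to (3R) at C3 of the chroman (B-ring atoms primed), and both antipodes of the peptide thiol catalyst are taken as accessible.

**Route**

Step 1
Reactants: 1 2,4,6-trihydroxybenzaldehyde
Product: 2 2,6-dihydroxy-4-methoxybenzaldehyde
Conditions: Me2SO4 (1.0 equiv), K2CO3 (1.0 equiv), acetone, 0 °C → rt
Reagents that add atoms: dimethyl sulfate, COS(=O)(=O)OC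
Why: Williamson O-methylation is selective for the 4-OH because it is the most acidic hydroxyl (para to CHO) and the only one not ortho to and hydrogen-bonded with the formyl group, and the product stays symmetric so its two remaining OH groups are equivalent.

Step 2
Reactants: 3 1-(2,4-dihydroxyphenyl)ethan-1-one
Product: 4 1-[2-hydroxy-4-(triisopropylsilyloxy)phenyl]ethan-1-one
Conditions: TIPSCl (1.05 equiv), imidazole (2.2 equiv), DMF, 0 °C → rt
Reagents that add atoms: triisopropylsilyl chloride, CC(C)[Si](Cl)(C(C)C)C(C)C
Why: O-silylation occurs only at the free 4-OH because the 2-OH is locked in a hydrogen bond to the acetyl group and is hindered toward the bulky silyl chloride.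

Step 3
Reactants: 4 1-[2-hydroxy-4-(triisopropylsilyloxy)phenyl]ethan-1-one; 5 3-chloro-3-methylbut-1-yne
Product: 6 1-[2-(2-methylbut-3-yn-2-yloxy)-4-(triisopropylsilyloxy)phenyl]ethan-1-one
Conditions: 5 (1.5 equiv), DBU (1.6 equiv), CuCl2·2H2O (1 mol%), dry MeCN, 0 °C → rt
Reagents that add atoms: none
Why: Copper-catalysed propargylic etherification (phenoxide attack on a copper allenylidene from the tertiary propargyl chloride) puts the 1,1-dimethylpropargyl group on the only free OH, which is the oxygen that must become the chromene oxygen.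

Step 4
Reactants: 6 1-[2-(2-methylbut-3-yn-2-yloxy)-4-(triisopropylsilyloxy)phenyl]ethan-1-one
Product: 7 2-methyl-2-[2-(2-methylbut-3-yn-2-yloxy)-4-(triisopropylsilyloxy)phenyl]oxirane (racemic)
Conditions: Me3S+ I− (1.5 equiv), n-BuLi (1.4 equiv), THF, −10 °C → rt
Reagents that add atoms: trimethylsulfonium iodide, C[S+](C)C.[I-]
Why: Corey–Chaykovsky epoxidation (ylide addition to the ketone, then ring closure with loss of Me2S) adds the future C2 carbon; the ylide is too weak a base to touch the alkyne C–H, and the racemic stereocentre is erased in step 5.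

Step 5
Reactants: 7 2-methyl-2-[2-(2-methylbut-3-yn-2-yloxy)-4-(triisopropylsilyloxy)phenyl]oxirane (racemic)
Product: 8 2-[2-(2-methylbut-3-yn-2-yloxy)-4-(triisopropylsilyloxy)phenyl]prop-2-en-1-ol
Conditions: LDA (3.0 equiv), THF, 0 °C → rt; then H2O
Reagents that add atoms: none
Why: Base-mediated epoxide-to-allylic-alcohol isomerisation (syn β-elimination) can only take a proton from the methyl group, so the 2-arylallyl alcohol is the single possible elimination product; the excess base covers the reversibly deprotonated alkyne C–H.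

Step 6
Reactants: 2 2,6-dihydroxy-4-methoxybenzaldehyde; 8 2-[2-(2-methylbut-3-yn-2-yloxy)-4-(triisopropylsilyloxy)phenyl]prop-2-en-1-ol
Product: 9 2-hydroxy-4-methoxy-6-({2-[2-(2-methylbut-3-yn-2-yloxy)-4-(triisopropylsilyloxy)phenyl]prop-2-en-1-yl}oxy)benzaldehyde
Conditions: 2 (1.5 equiv), PPh3 (1.3 equiv), DIAD (1.3 equiv), THF, 0 °C → rt
Reagents that add atoms: none
Why: Mitsunobu etherification of the acidic salicylaldehyde-type phenol with the primary allylic alcohol gives one mono-ether because the two OH groups of 2 are equivalent, SN2 and SN2′ attack give the same product, and the remaining OH is deactivated by chelation.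

Step 7
Reactants: 9 2-hydroxy-4-methoxy-6-({2-[2-(2-methylbut-3-yn-2-yloxy)-4-(triisopropylsilyloxy)phenyl]prop-2-en-1-yl}oxy)benzaldehyde
Product: 11 3-{2-[2,2-dimethyl-5-(triisopropylsilyloxy)-2H-chromen-8-yl]prop-2-en-1-yl}-2,6-dihydroxy-4-methoxybenzaldehyde, via chromene allyl ether 10 (not isolated)
Conditions: PhNEt2 (0.05 M), 190 °C, sealed tube, Ar, 3 h
Reagents that add atoms: none
Why: The aryl propargyl ether first undergoes Claisen rearrangement, 1,5-H shift and oxa-6π electrocyclisation onto C3′ (its only free ortho position) to close the chromene, and the aromatic Claisen rearrangement then moves the 2-arylallyl group from oxygen to the ring carbon, where the ortho and para pathways give the same compound because the A ring is symmetric.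

Step 8
Reactants: 11 3-{2-[2,2-dimethyl-5-(triisopropylsilyloxy)-2H-chromen-8-yl]prop-2-en-1-yl}-2,6-dihydroxy-4-methoxybenzaldehyde
Product: 12 (3R)-3-[2,2-dimethyl-5-(triisopropylsilyloxy)-2H-chromen-8-yl]-7-hydroxy-5-methoxy-3,4-dihydro-2H-chromene-8-carbaldehyde
Conditions: 3,6-di-tert-butyl-9-mesityl-10-phenylacridinium BF4 (3 mol%), cysteine β-turn peptide thiol Boc-Cys-Pro-Aib-Phe-NMe2 (15 mol%, Pro of the opposite series to Cys and Phe; one antipode, chosen in a first screen to give 3R), PhCF3/DCE 1:1 (0.02 M), 450 nm LEDs, −20 °C, Ar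
Reagents that add atoms: none
Why: Proposed new method: an enantioselective anti-Markovnikov 6-endo hydroetherification by dual acridinium photoredox and chiral thiol hydrogen-atom-transfer catalysis, in which the excited acridinium oxidises the electron-rich α-substituted styrene to its radical cation, the neighbouring A-ring OH (the only one that can reach) adds to the terminal CH2 to form the O1–C2 bond and a planar tertiary benzylic C3 radical, and the peptide thiol, docked by hydrogen bonds to the 7-OH/8-CHO edge, delivers H to one face to set (3R) before its thiyl radical is reduced by the acridine radical and reprotonated; the closest known reaction types are the racemic acridinium/thiol anti-Markovnikov hydroetherification of alkenols and enantioselective H-atom transfer from chiral peptide or sugar thiols to prochiral carbon radicals.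

Step 9
Reactants: 12 (3R)-3-[2,2-dimethyl-5-(triisopropylsilyloxy)-2H-chromen-8-yl]-7-hydroxy-5-methoxy-3,4-dihydro-2H-chromene-8-carbaldehyde
Product: 13 (3R)-7-hydroxy-3-(5-hydroxy-2,2-dimethyl-2H-chromen-8-yl)-5-methoxy-3,4-dihydro-2H-chromene-8-carbaldehyde
Conditions: TBAF (1.2 equiv), AcOH (1.2 equiv), THF, 0 °C
Reagents that add atoms: none
Why: Fluoride-driven desilylation of the aryl silyl ether (strong Si–F bond), buffered with acetic acid, frees the 4′-OH without touching the aldehyde, the chromene or the non-acidic C3–H stereocentre.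

**Compound list**
1 | 2,4,6-trihydroxybenzaldehyde | O=Cc1c(O)cc(O)cc1O | starting material
2 | 2,6-dihydroxy-4-methoxybenzaldehyde | COc1cc(O)c(C=O)c(O)c1 | intermediate
3 | 1-(2,4-dihydroxyphenyl)ethan-1-one | CC(=O)c1ccc(O)cc1O | starting material
4 | 1-[2-hydroxy-4-(triisopropylsilyloxy)phenyl]ethan-1-one | CC(=O)c1ccc(O[Si](C(C)C)(C(C)C)C(C)C)cc1O | intermediate
5 | 3-chloro-3-methylbut-1-yne | C#CC(C)(C)Cl | starting material
6 | 1-[2-(2-methylbut-3-yn-2-yloxy)-4-(triisopropylsilyloxy)phenyl]ethan-1-one | CC(=O)c1ccc(O[Si](C(C)C)(C(C)C)C(C)C)cc1OC(C)(C)C#C | intermediate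
7 | 2-methyl-2-[2-(2-methylbut-3-yn-2-yloxy)-4-(triisopropylsilyloxy)phenyl]oxirane (racemic) | CC1(CO1)c1ccc(O[Si](C(C)C)(C(C)C)C(C)C)cc1OC(C)(C)C#C | intermediate
8 | 2-[2-(2-methylbut-3-yn-2-yloxy)-4-(triisopropylsilyloxy)phenyl]prop-2-en-1-ol | C=C(CO)c1ccc(O[Si](C(C)C)(C(C)C)C(C)C)cc1OC(C)(C)C#C | intermediate
9 | 2-hydroxy-4-methoxy-6-({2-[2-(2-methylbut-3-yn-2-yloxy)-4-(triisopropylsilyloxy)phenyl]prop-2-en-1-yl}oxy)benzaldehyde | COc1cc(O)c(C=O)c(OCC(=C)c2ccc(O[Si](C(C)C)(C(C)C)C(C)C)cc2OC(C)(C)C#C)c1 | intermediate
10 | 2-({2-[2,2-dimethyl-5-(triisopropylsilyloxy)-2H-chromen-8-yl]prop-2-en-1-yl}oxy)-6-hydroxy-4-methoxybenzaldehyde (chromene allyl ether) | COc1cc(O)c(C=O)c(OCC(=C)c2ccc(O[Si](C(C)C)(C(C)C)C(C)C)c3c2OC(C)(C)C=C3)c1 | intermediate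
11 | 3-{2-[2,2-dimethyl-5-(triisopropylsilyloxy)-2H-chromen-8-yl]prop-2-en-1-yl}-2,6-dihydroxy-4-methoxybenzaldehyde | COc1cc(O)c(C=O)c(O)c1CC(=C)c1ccc(O[Si](C(C)C)(C(C)C)C(C)C)c2c1OC(C)(C)C=C2 | intermediate
12 | (3R)-3-[2,2-dimethyl-5-(triisopropylsilyloxy)-2H-chromen-8-yl]-7-hydroxy-5-methoxy-3,4-dihydro-2H-chromene-8-carbaldehyde | COc1cc(O)c(C=O)c2c1C[C@H](c1ccc(O[Si](C(C)C)(C(C)C)C(C)C)c3c1OC(C)(C)C=C3)CO2 | intermediate
13 | (3R)-7-hydroxy-3-(5-hydroxy-2,2-dimethyl-2H-chromen-8-yl)-5-methoxy-3,4-dihydro-2H-chromene-8-carbaldehyde | COc1cc(O)c(C=O)c2c1C[C@H](c1ccc(O)c3c1OC(C)(C)C=C3)CO2 | target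

**Step count**
Total: 9 steps. Longest linear sequence: 8 steps (3 → 13, steps 2 to 9); step 1 is a one-step side branch.

**Steps most likely to fail**

Step 8 (the proposed new method). The two faces of the chroman-3-yl radical differ only by an OCH2 and an ArCH2 ring arm, so the enantiomeric excess may be modest. Hydrogen transfer from an alkyl thiol to a benzylic radical is also reversible and can erode it with time. The chromene double bond shares the oxidised arene and may divert some material, which is why the reaction is run dilute and cold. The fallback sets out from 11 and comes back at 12. The cyclisation is run with the established achiral pair 9-mesityl-10-methylacridinium tetrafluoroborate and thiophenol under blue light to give racemic 3-[2,2-dimethyl-5-(triisopropylsilyloxy)-2H-chromen-8-yl]-7-hydroxy-5-methoxy-3,4-dihydro-2H-chromene-8-carbaldehyde F1. The enantiomers are then separated by preparative chiral SFC on a polysaccharide carbamate phase; 12 is kept and the (3S)-enantiomer F2 is discarded. This replaces catalyst control by resolution and costs half the material. It answers a low ee but not a failure of the radical-cation cyclisation itself, since it uses the same manifold.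

Step 7. The 2-arylallyl ether may rearrange slowly. At 190 °C the product, an acidic phenol next to an aryl-stabilised 1,1-disubstituted alkene, can also close the Markovnikov way to a 2-aryl-2-methyl-2,3-dihydrobenzofuran; the basic solvent is chosen to suppress this. The fallback sets out from 9 and comes back at 11. Pd(PPh3)4 (5 mol%) in THF at 50 °C ionises the allyl aryl ether to a 2-aryl-π-allylpalladium phenoxide pair that recombines at carbon (Tsuji–Trost O-to-C allyl transfer; attack at either nucleophilic ring carbon gives the same compound). This gives 2,6-dihydroxy-4-methoxy-3-{2-[2-(2-methylbut-3-yn-2-yloxy)-4-(triisopropylsilyloxy)phenyl]prop-2-en-1-yl}benzaldehyde F3. Its propargyl ether alone is then rearranged in xylene at 130 °C to 11, about 60 °C below the temperature the allyl Claisen needs.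

Step 5. The electron-rich 2-aryl-2-methyloxirane may rearrange to the aldehyde or react sluggishly with the amide base. The fallback sets out from 6 and comes back at 8, bypassing 7. Wittig methylenation of the ketone (Ph3P=CH2 from Ph3PCH3Br and KOtBu, THF) gives 2-(2-methylbut-3-yn-2-yloxy)-1-(prop-1-en-2-yl)-4-(triisopropylsilyloxy)benzene F4. Allylic hydroxylation of its methyl group with SeO2 (0.5 equiv) and t-BuOOH in CH2Cl2 then gives 8.

Further compounds
F1 | step 8 | racemic 3-[2,2-dimethyl-5-(triisopropylsilyloxy)-2H-chromen-8-yl]-7-hydroxy-5-methoxy-3,4-dihydro-2H-chromene-8-carbaldehyde | COc1cc(O)c(C=O)c2c1CC(c1ccc(O[Si](C(C)C)(C(C)C)C(C)C)c3c1OC(C)(C)C=C3)CO2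
F2 | step 8 | (3S)-3-[2,2-dimethyl-5-(triisopropylsilyloxy)-2H-chromen-8-yl]-7-hydroxy-5-methoxy-3,4-dihydro-2H-chromene-8-carbaldehyde | COc1cc(O)c(C=O)c2c1C[C@@H](c1ccc(O[Si](C(C)C)(C(C)C)C(C)C)c3c1OC(C)(C)C=C3)CO2
F3 | step 7 | 2,6-dihydroxy-4-methoxy-3-{2-[2-(2-methylbut-3-yn-2-yloxy)-4-(triisopropylsilyloxy)phenyl]prop-2-en-1-yl}benzaldehyde | COc1cc(O)c(C=O)c(O)c1CC(=C)c1ccc(O[Si](C(C)C)(C(C)C)C(C)C)cc1OC(C)(C)C#C
F4 | step 5 | 2-(2-methylbut-3-yn-2-yloxy)-1-(prop-1-en-2-yl)-4-(triisopropylsilyloxy)benzene | C=C(C)c1ccc(O[Si](C(C)C)(C(C)C)C(C)C)cc1OC(C)(C)C#C
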